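**Plan**

- Ring labels: ring A is the 2,4-dihydroxyphenyl ketone ring, ring B its β-aryl ring (4-hydroxyphenyl), ring C the second resorcinol ketone ring (bonded through its C1 to C3 of ring B, acylated at its C5), ring D the terminal 4-hydroxyphenyl ring.
- Retrosynthesis first cuts the six O–CH3 bonds of a hexamethyl ether, then moves each carbonyl oxygen by a 1,3-shift onto the β-carbon, so that each enone becomes Ar–C≡C–CH(OH)–Ar′.
- Enabling feature: each carbonyl carbon sits on a ring with oxygen ortho and para to it (rings A and C) and each β-carbon on a ring with para oxygen (rings B and D). The alkyne carbon that must receive oxygen is therefore the more cationic one, and the hydroxyl that must leave is para-alkoxybenzylic.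
- Further cuts: the carbinol C–C(sp) bond next to ring B (acetylide plus aldehyde), the C5(ring C)–C(sp) bond (Sonogashira), and the ring B–ring C biaryl bond (Suzuki–Miyaura).
- Forward order: B–C biaryl, iodination at C5 of ring C, ring D arm by Sonogashira, ring A arm by acetylide addition, twofold Meyer–Schuster transposition, demethylation. All four rings are bought; none is built.
- Stereochemistry: the target has no stereocentre. Both E alkenes arise under thermodynamic control in the transposition, and the carbinol centres made on the way are uncontrolled and erased there.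

Key step: step 6

Assumption: 1-ethynyl-2,4-dimethoxybenzene and ethynylmagnesium bromide (THF solution) are taken as purchasable; carbinol centres are carried as racemates or diastereomer mixtures because the key step destroys them.

**Route**

Step 1
Reactants: 1 3-bromo-4-methoxybenzaldehyde; 2 2,4-dimethoxyphenylboronic acid
Product: 3 3-(2,4-dimethoxyphenyl)-4-methoxybenzaldehyde
Conditions: Pd(PPh3)4 (3 mol%), K2CO3, DME/H2O, 85 °C
Reagents that add atoms: none
Why: Suzuki–Miyaura cross-coupling of an aryl bromide with an electron-rich arylboronic acid is routine and tolerates the free aldehyde, and a modest excess of 2 should offset its protodeboronation.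

Step 2
Reactants: 3 3-(2,4-dimethoxyphenyl)-4-methoxybenzaldehyde
Product: 4 3-(5-iodo-2,4-dimethoxyphenyl)-4-methoxybenzaldehyde
Conditions: NIS (1.05 equiv), TFA (cat.), MeCN, rt, dark
Reagents that add atoms: N-iodosuccinimide, O=C1CCC(=O)N1I
Why: Electrophilic aromatic iodination with acid-activated NIS should go to C5 of ring C (numbered from the biaryl carbon), the only unhindered position that is para to one methoxy group and ortho to the other, whereas C3 is flanked by two methoxy groups and ring B is deactivated by its formyl group.

Step 3
Reactants: 5 4-methoxybenzaldehyde; 6 ethynylmagnesium bromide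
Product: 7 1-(4-methoxyphenyl)prop-2-yn-1-ol (racemic)
Conditions: THF, 0 °C to rt; aq. NH4Cl
Reagents that add atoms: none
Why: Grignard 1,2-addition of an alkynyl nucleophile to a non-enolisable aldehyde, in which the new carbinol centre forms without control (racemate), which does not matter because step 6 removes it.

Step 4
Reactants: 4 3-(5-iodo-2,4-dimethoxyphenyl)-4-methoxybenzaldehyde; 7 1-(4-methoxyphenyl)prop-2-yn-1-ol
Product: 8 3-{5-[3-hydroxy-3-(4-methoxyphenyl)prop-1-yn-1-yl]-2,4-dimethoxyphenyl}-4-methoxybenzaldehyde (racemic)
Conditions: PdCl2(PPh3)2 (3 mol%), CuI (5 mol%), Et3N, THF, rt to 45 °C, degassed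
Reagents that add atoms: none
Why: Sonogashira coupling of an aryl iodide with a terminal alkyne proceeds near room temperature beside a free aldehyde and a free propargylic hydroxyl, and the electron-rich ring C together with the low temperature should suppress base-mediated propargyl–allenyl isomerisation, which would put the carbonyl on the wrong carbon.

Step 5
Reactants: 8 3-{5-[3-hydroxy-3-(4-methoxyphenyl)prop-1-yn-1-yl]-2,4-dimethoxyphenyl}-4-methoxybenzaldehyde; 9 1-ethynyl-2,4-dimethoxybenzene
Product: 11 bis-propargylic diol (mixture of diastereomers), via lithium acetylide 10 (not isolated)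
Conditions: 9 (2.5 equiv), n-BuLi (2.4 equiv), THF, −78 °C; then 8, −78 to 0 °C; aq. NH4Cl; Et3N-deactivated silica
Reagents that add atoms: none
Why: 1,2-Addition of a lithium acetylide to an aromatic aldehyde, in which the first equivalent is spent on the free hydroxyl of 8 and the second adds to the formyl group, the new carbinol centre forming without control so that 11 is a diastereomer mixture that step 6 converges.

Step 6
Reactants: 11 bis-propargylic diol
Product: 12 rhuschalcone VI hexamethyl ether (both alkenes E)
Conditions: (Ph3P)AuNTf2 (5 mol%), MeOH (2 equiv), toluene, rt, dark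
Reagents that add atoms: none
Why: Cationic monovalent gold binds each alkyne and methanol adds anti at the alkyne carbon that carries ring A or ring C, where the ortho and para methoxy groups stabilise the developing positive charge, while the inductively withdrawing carbinol disfavours attack at the other carbon. The resulting vinylgold enol ether expels the benzylic hydroxyl, an ionisation helped by the para-methoxy group of ring B or ring D, and the water set free returns at the oxocarbenium carbon, so that methanol is released and protodeauration leaves the aryl ketone with the C=C bond at the former carbinol carbon. The closest known reaction type is the gold-catalysed Meyer–Schuster rearrangement of secondary 1,3-diarylpropargylic alcohols to chalcones with a protic additive, here run on two such units in one molecule; being an isomerisation, it needs no stoichiometry balanced between the arms. No ring is closed and no stereocentre is created, and because the two carbinol centres vanish, the diastereomer mixture converges on one product. Both alkenes should emerge E because the allenyl and dienol-type intermediates equilibrate to the conjugated trans enone. The selectivity needed is oxygen delivery to the aryl-bearing alkyne carbons in preference to 5-endo attack by the neighbouring methoxy oxygen or to plain ionisation of the carbinols, and it is secured by the electron push of rings A and C, by the non-transferable methyl groups and by the neutral, mild catalyst.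

Step 7
Reactants: 12 rhuschalcone VI hexamethyl ether
Product: 13 rhuschalcone VI
Conditions: BBr3 (excess), CH2Cl2, −78 °C to rt, dark; then ice/H2O
Reagents that add atoms: none
Why: Exhaustive BBr3 cleavage of aryl methyl ethers is an established way to unmask polyhydroxychalcones, the two methoxy groups ortho to the ketones going first through boron chelation, which also shields the enones, while the E alkenes are untouched.

**Compound list**

1 | 3-bromo-4-methoxybenzaldehyde | COc1ccc(C=O)cc1Br | starting material
2 | 2,4-dimethoxyphenylboronic acid | COc1ccc(B(O)O)c(OC)c1 | starting material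
3 | 3-(2,4-dimethoxyphenyl)-4-methoxybenzaldehyde | COc1ccc(C=O)cc1-c1ccc(OC)cc1OC | intermediate
4 | 3-(5-iodo-2,4-dimethoxyphenyl)-4-methoxybenzaldehyde | COc1ccc(C=O)cc1-c1cc(I)c(OC)cc1OC | intermediate
5 | 4-methoxybenzaldehyde | COc1ccc(C=O)cc1 | starting material
6 | ethynylmagnesium bromide | C#C[Mg]Br | starting material
7 | 1-(4-methoxyphenyl)prop-2-yn-1-ol (racemic) | C#CC(O)c1ccc(OC)cc1 | intermediate
8 | 3-{5-[3-hydroxy-3-(4-methoxyphenyl)prop-1-yn-1-yl]-2,4-dimethoxyphenyl}-4-methoxybenzaldehyde (racemic) | COc1ccc(C=O)cc1-c1cc(C#CC(O)c2ccc(OC)cc2)c(OC)cc1OC | intermediate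
9 | 1-ethynyl-2,4-dimethoxybenzene | C#Cc1ccc(OC)cc1OC | starting material
10 | lithium (2,4-dimethoxyphenyl)acetylide | [Li]C#Cc1ccc(OC)cc1OC | intermediate
11 | 3-(2,4-dimethoxyphenyl)-1-{3-[5-(3-hydroxy-3-(4-methoxyphenyl)prop-1-yn-1-yl)-2,4-dimethoxyphenyl]-4-methoxyphenyl}prop-2-yn-1-ol (bis-propargylic diol, mixture of diastereomers) | OC(C#Cc1ccc(OC)cc1OC)c1ccc(OC)c(-c2cc(C#CC(O)c3ccc(OC)cc3)c(OC)cc2OC)c1 | intermediate
12 | rhuschalcone VI hexamethyl ether, (E)-1-(2,4-dimethoxyphenyl)-3-{3-[2,4-dimethoxy-5-((E)-3-(4-methoxyphenyl)acryloyl)phenyl]-4-methoxyphenyl}prop-2-en-1-one | O=C(/C=C/c1ccc(OC)c(-c2cc(C(=O)/C=C/c3ccc(OC)cc3)c(OC)cc2OC)c1)c1ccc(OC)cc1OC | intermediate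
13 | rhuschalcone VI | O=C(/C=C/c1ccc(O)c(-c2cc(C(=O)/C=C/c3ccc(O)cc3)c(O)cc2O)c1)c1ccc(O)cc1O | target

**Count**

Total steps: 7. Longest linear sequence: 6 steps (steps 1, 2, 4, 5, 6, 7, from compound 1); step 3 is a one-step branch.

**Steps most likely to fail**

Step 6. Ionisation of the two electron-rich benzylic carbinols to propargylic cations (solvolysis to methyl ethers, ether dimerisation, oligomerisation) may outrun the gold-mediated oxygen transfer, or the second arm may stall once the first enone competes for the catalyst. The fallback gives up the alkyne precursors and builds both enones by aldol condensation. It sets out from iodide 4, which is condensed with 2′,4′-dimethoxyacetophenone (CC(=O)c1ccc(OC)cc1OC; KOH, EtOH/THF, rt; Claisen–Schmidt) to give iodo chalcone F1. Stille coupling with tributyl(1-ethoxyvinyl)stannane (PdCl2(PPh3)2, toluene, 100 °C) should give enol ether F2, which dilute aqueous HCl in THF hydrolyses to methyl ketone F3. A second Claisen–Schmidt condensation of F3 with aldehyde 5 (KOH, EtOH, rt, excess aldehyde to outpace Michael addition) comes back to the route at hexamethyl ether 12.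

Step 7. Cleavage of the four non-chelated methyl ethers may remain incomplete at temperatures the enones tolerate, and the acid present may trigger oxa-Michael closure of the freed 2′-hydroxy enones or HBr addition. The fallback uses the ring closure instead of avoiding it. It sets out from hexamethyl ether 12: refluxing 48% HBr in AcOH should remove all six methyl groups while both arms close to chromanones, giving bis-flavanone F4 (mixture of diastereomers), in which the enones are masked. Brief treatment with aqueous KOH in EtOH at rt under argon should reopen both rings by E1cB elimination, the open 2′-hydroxychalcone being favoured because neither ketone ring has a second ortho hydroxyl, and cold acidification comes back to the route at target 13.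

Step 5. The free hydroxyl of 8 consumes the first equivalent of acetylide, and the lithium alkoxide so formed may aggregate or precipitate at −78 °C, so that addition of the bulky aryl acetylide to the formyl group stays incomplete. The fallback makes the ring A–C(sp) bond by cross-coupling instead. It sets out from aldehyde 8, which with excess ethynylmagnesium bromide 6 (THF, 0 °C; aq. NH4Cl) should give terminal alkyne diol F5. Sonogashira coupling of its single terminal alkyne with 1-iodo-2,4-dimethoxybenzene (COc1ccc(I)c(OC)c1; PdCl2(PPh3)2, CuI, Et3N, THF, rt) comes back to the route at diol 11.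

**Further compounds**

F1 | step 6 | (E)-1-(2,4-dimethoxyphenyl)-3-[3-(5-iodo-2,4-dimethoxyphenyl)-4-methoxyphenyl]prop-2-en-1-one | O=C(/C=C/c1ccc(OC)c(-c2cc(I)c(OC)cc2OC)c1)c1ccc(OC)cc1OC
F2 | step 6 | (E)-1-(2,4-dimethoxyphenyl)-3-{3-[5-(1-ethoxyvinyl)-2,4-dimethoxyphenyl]-4-methoxyphenyl}prop-2-en-1-one | O=C(/C=C/c1ccc(OC)c(-c2cc(C(=C)OCC)c(OC)cc2OC)c1)c1ccc(OC)cc1OC
F3 | step 6 | (E)-3-[3-(5-acetyl-2,4-dimethoxyphenyl)-4-methoxyphenyl]-1-(2,4-dimethoxyphenyl)prop-2-en-1-one | O=C(/C=C/c1ccc(OC)c(-c2cc(C(C)=O)c(OC)cc2OC)c1)c1ccc(OC)cc1OC
F4 | step 7 | 7-hydroxy-6-[2-hydroxy-5-(7-hydroxy-4-oxochroman-2-yl)phenyl]-2-(4-hydroxyphenyl)chroman-4-one (bis-flavanone, mixture of diastereomers) | O=C1CC(c2ccc(O)c(-c3cc4c(cc3O)OC(c5ccc(O)cc5)CC4=O)c2)Oc6cc(O)ccc16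
F5 | step 5 | 1-{3-[5-(3-hydroxy-3-(4-methoxyphenyl)prop-1-yn-1-yl)-2,4-dimethoxyphenyl]-4-methoxyphenyl}prop-2-yn-1-ol (mixture of diastereomers) | C#CC(O)c1ccc(OC)c(-c2cc(C#CC(O)c3ccc(OC)cc3)c(OC)cc2OC)c1
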